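**Retrosynthetic overview**

1. The target is read as 1β‑O‑[(E)‑4‑methoxycinnamoyl]‑6α‑hydroxypolygodial; late acylation at C1 and redox adjustment at C11/C12 lead back to a dimethyl 1β‑alkoxy‑6α‑hydroxydrim‑7‑ene‑11,12‑dioate.
2. The C7=C8/C9–H array is traced to a C8=C9 diester (deconjugation), and the 5α‑H/6α‑OH pair to a C5=C6 alkene (hydroboration), so ring B becomes a cyclohexa‑1,4‑diene.
3. Key disconnection: C7–C8 and C9–C10 by Diels–Alder reaction of a ring‑A 2‑vinylcyclohexene (C7=C6–C5=C10) with dimethyl acetylenedicarboxylate (C8≡C9 carrying C11 and C12).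
4. Enabling feature: ring B (C5–C10) carries its two formyl carbons C11/C12 on the adjacent atoms C9/C8, with C6–OH/C5–H across the ring, i.e. it is a masked 1,4‑cyclohexadiene‑1,2‑dicarboxylate. The C1 oxygen sits on the ring‑A carbon next to the diene terminus C10 and relays its configuration to the quaternary centre.
5. Ring order: ring A from 4,4‑dimethylcyclohexane‑1,3‑dione (C1 set by CBS reduction), then ring B by the cycloaddition; C5, C6 and C9 follow by substrate control.

Key step: step 6

Remark: drimane numbering is used (ring A = C1–C5/C10, ring B = C5–C10, C11 on C9, C12 on C8); β is the face of the C10 methyl. Compounds 1, 2, 4, 6, 10, 12, 14, 15, 21 and 24 are assumed to be commercial.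

**Route**

Step 1
Reactants: 1 4,4-dimethylcyclohexane-1,3-dione; 2 iodomethane
Product: 3 2,4,4-trimethylcyclohexane-1,3-dione
Conditions: MeI, K2CO3, acetone, reflux
Reagents that add atoms: iodomethane (2), CI
Why: C‑alkylation of the doubly activated C2 position of a cyclic 1,3‑diketone enolate; no stereocentre is retained.

Step 2
Reactants: 3 2,4,4-trimethylcyclohexane-1,3-dione; 4 2-methylpropan-1-ol
Product: 5 3-isobutoxy-2,6,6-trimethylcyclohex-2-en-1-one
Conditions: i-BuOH, TsOH (cat.), toluene, reflux, Dean–Stark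
Reagents that add atoms: 2-methylpropan-1-ol (4), CC(C)CO
Why: Acid‑catalysed enol etherification (vinylogous ester formation) should occur at the carbonyl remote from the gem‑dimethyl carbon, leaving the hindered carbonyl for step 3.

Step 3
Reactants: 5 3-isobutoxy-2,6,6-trimethylcyclohex-2-en-1-one; 6 vinylmagnesium bromide
Product: 8 2,4,4-trimethyl-3-vinylcyclohex-2-en-1-one, via bromomagnesium alkoxide 7 (not isolated)
Conditions: CH2=CHMgBr, THF, 0 °C → rt; then 1 M HCl, rt
Reagents that add atoms: vinylmagnesium bromide (6), C=C[Mg]Br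
Why: Stork–Danheiser alkylative carbonyl transposition: 1,2‑addition to the vinylogous ester, then acid hydrolysis and loss of isobutanol place the vinyl group next to the gem‑dimethyl carbon.

Step 4
Reactants: 8 2,4,4-trimethyl-3-vinylcyclohex-2-en-1-one
Product: 9 (R)-2,4,4-trimethyl-3-vinylcyclohex-2-en-1-ol
Conditions: (S)-Me-CBS (0.15 equiv), catecholborane, toluene, −78 °C
Reagents that add atoms: none
Why: Corey–Bakshi–Shibata reduction; the α‑methyl alkenyl arm acts as the large group and CH2 as the small one, so the (S)‑catalyst should give the (R)‑carbinol (future C1), and catecholborane leaves the diene untouched.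

Step 5
Reactants: 9 (R)-2,4,4-trimethyl-3-vinylcyclohex-2-en-1-ol; 10 4-methoxybenzyl chloride
Product: 11 (R)-2,4,4-trimethyl-3-vinylcyclohex-2-en-1-yl 4-methoxybenzyl ether
Conditions: NaH, PMBCl, Bu4NI (cat.), THF/DMF, 0 °C → rt
Reagents that add atoms: 4-methoxybenzyl chloride (10), COc1ccc(CCl)cc1
Why: Williamson etherification of the allylic alkoxide; the C1 centre is not touched.

Step 6
Reactants: 11 (R)-2,4,4-trimethyl-3-vinylcyclohex-2-en-1-yl 4-methoxybenzyl ether; 12 dimethyl acetylenedicarboxylate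
Product: 13 dimethyl 1β-(4-methoxybenzyloxy)drima-5,8-diene-11,12-dioate
Conditions: DMAD (3 equiv), BHT (cat.), neat (or toluene, sealed tube), 110 °C
Reagents that add atoms: dimethyl acetylenedicarboxylate (12), COC(=O)C#CC(=O)OC
Why: A concerted, suprafacial thermal [4+2] cycloaddition (normal electron demand) between the s‑cis diene C7=C6–C5=C10 of 11 and the alkyne C8≡C9 of 12 forms C7–C8 and C9–C10 together and leaves ring B as a cyclohexa‑1,4‑diene (C5=C6, C8=C9). The closest known reaction type is the thermal Diels–Alder reaction of 1‑vinyl‑2,6,6‑trimethylcyclohexene‑type dienes with acetylenedicarboxylates. Ring B is closed by intermolecular [4+2] annulation onto ring A. The only new stereocentre, quaternary C10, is controlled by C1: A(1,2) strain with the C10 methyl holds the C1 ether pseudoaxial, so it covers one face of the diene terminus and C9 should bond from the opposite face, placing the C10 methyl cis to the C1 oxygen as in the target. Facial selectivity is the only selectivity required, because the dienophile is symmetric (no regiochemistry) and linear (no endo/exo issue), and the C4 gem‑dimethyl group lies on the far side of the diene from the incoming alkyne. An oxygen‑tethered intramolecular variant is deliberately avoided, since it would deliver C9 syn to the C1 oxygen.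

Step 7
Reactants: 13 dimethyl 1β-(4-methoxybenzyloxy)drima-5,8-diene-11,12-dioate; 14 borane (as BH3·THF); 15 sodium perborate (as tetrahydrate)
Product: 17 dimethyl 6α-hydroxy-1β-(4-methoxybenzyloxy)-5α-drim-8-ene-11,12-dioate, via C6 alkylborane 16 (not isolated)
Conditions: BH3·THF, THF, 0 °C → rt; then NaBO3·4H2O, THF/H2O, rt
Reagents that add atoms: borane (14), B; sodium perborate (15), [Na+].[Na+].O[B-]1(O)OO[B-](O)(O)OO1
Why: Brown hydroboration–oxidation; BH3 should add syn to the trisubstituted C5=C6 bond from the α face (opposite the C10 methyl, as with Δ5‑steroids) with boron at C6, and stereoretentive oxidation gives 5α‑H and 6α‑OH, while the tetrasubstituted electron‑poor C8=C9 diester alkene is left.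

Step 8
Reactants: 17 dimethyl 6α-hydroxy-1β-(4-methoxybenzyloxy)-5α-drim-8-ene-11,12-dioate
Product: 19 dimethyl 6α-hydroxy-1β-(4-methoxybenzyloxy)-5α,9α-drim-7-ene-11,12-dioate, via dilithium alkoxide-dienolate 18 (not isolated)
Conditions: LDA (3.2 equiv), THF, −78 → −40 °C; then AcOH, −78 °C
Reagents that add atoms: none
Why: Deconjugative isomerisation through the extended enolate: γ‑deprotonation at C7 and kinetic α‑protonation at C9 from the α face (opposite the C10 methyl) should give 9α‑H and the C7=C8 enoate; the C6 oxygen is carried as its lithium alkoxide (Fráter–Seebach‑type dianion), which cannot leave and so blocks elimination across C6–C7.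

Step 9
Reactants: 19 dimethyl 6α-hydroxy-1β-(4-methoxybenzyloxy)-5α,9α-drim-7-ene-11,12-dioate
Product: 20 1β-(4-methoxybenzyloxy)drim-7-ene-6α,11,12-triol
Conditions: DIBAL-H (7 equiv), CH2Cl2, −78 → 0 °C; Rochelle salt work-up
Reagents that add atoms: none
Why: 1,2‑Reduction of both esters by a non‑basic hydride, which should leave the C9 centre and the C7=C8 bond intact.

Step 10
Reactants: 20 1β-(4-methoxybenzyloxy)drim-7-ene-6α,11,12-triol; 21 triethylsilyl trifluoromethanesulfonate
Product: 22 1β-(4-methoxybenzyloxy)-6α,11,12-tris(triethylsilyloxy)drim-7-ene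
Conditions: TESOTf (3.6 equiv), 2,6-lutidine, CH2Cl2, −78 → 0 °C
Reagents that add atoms: triethylsilyl trifluoromethanesulfonate (21), CC[Si](CC)(CC)OS(=O)(=O)C(F)(F)F
Why: Exhaustive silylation with a silyl triflate, reactive enough for the hindered C6 hydroxyl; the PMB ether is stable under buffered low‑temperature conditions.

Step 11
Reactants: 22 1β-(4-methoxybenzyloxy)-6α,11,12-tris(triethylsilyloxy)drim-7-ene
Product: 23 6α,11,12-tris(triethylsilyloxy)drim-7-en-1β-ol
Conditions: DDQ, CH2Cl2/pH 7 buffer, 0 °C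
Reagents that add atoms: none
Why: Oxidative cleavage of the PMB ether (benzylic hydride abstraction, hemiacetal hydrolysis); it is orthogonal to the silyl ethers and occurs at the benzylic carbon, remote from the hindered C1.

Step 12
Reactants: 23 6α,11,12-tris(triethylsilyloxy)drim-7-en-1β-ol; 24 (E)-4-methoxycinnamoyl chloride
Product: 25 6α,11,12-tris(triethylsilyloxy)drim-7-en-1β-yl (E)-4-methoxycinnamate
Conditions: Et3N, DMAP (1 equiv), CH2Cl2, 0 → 35 °C
Reagents that add atoms: (E)-4-methoxycinnamoyl chloride (24), COc1ccc(/C=C/C(Cl)=O)cc1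
Why: DMAP‑mediated acylation of the equatorial C1 alcohol through the acylpyridinium ion; the E geometry comes with the reagent and C1 keeps its configuration (O–H bond only).

Step 13
Reactants: 25 6α,11,12-tris(triethylsilyloxy)drim-7-en-1β-yl (E)-4-methoxycinnamate
Product: 26 11,12-dioxo-6α-(triethylsilyloxy)drim-7-en-1β-yl (E)-4-methoxycinnamate
Conditions: (COCl)2, DMSO, CH2Cl2, −78 → −30 °C; then Et3N, −78 → −20 °C
Reagents that add atoms: none
Why: Swern oxidation applied directly to primary triethylsilyl ethers (a known reaction type): the chlorosulfonium reagent should cleave and oxidise the two primary ethers while the secondary C6 ether stays, and cold activation of both positions before base addition avoids lactol formation and C9 epimerisation.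

Step 14
Reactants: 26 11,12-dioxo-6α-(triethylsilyloxy)drim-7-en-1β-yl (E)-4-methoxycinnamate
Product: 27 1β-O-[(E)-4-methoxycinnamoyl]-6α-hydroxypolygodial (target)
Conditions: 48% aq. HF, MeCN, 0 °C
Reagents that add atoms: none
Why: Acidic, base‑free desilylation of the secondary silyl ether, which should leave the cinnamate, the enal and the epimerisable C9 aldehyde untouched.

**Compound list**

1 | 4,4-dimethylcyclohexane-1,3-dione | CC1(C)CCC(=O)CC1=O | starting material
2 | iodomethane | CI | starting material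
3 | 2,4,4-trimethylcyclohexane-1,3-dione | CC1C(=O)CCC(C)(C)C1=O | intermediate
4 | 2-methylpropan-1-ol (isobutanol) | CC(C)CO | starting material
5 | 3-isobutoxy-2,6,6-trimethylcyclohex-2-en-1-one | CC(C)COC1=C(C)C(=O)C(C)(C)CC1 | intermediate
6 | vinylmagnesium bromide | C=C[Mg]Br | starting material
7 | bromomagnesium alkoxide of 3-isobutoxy-2,6,6-trimethyl-1-vinylcyclohex-2-en-1-ol | CC(C)COC1=C(C)C(O[Mg]Br)(C=C)C(C)(C)CC1 | intermediate
8 | 2,4,4-trimethyl-3-vinylcyclohex-2-en-1-one | O=C1CCC(C)(C)C(C=C)=C1C | intermediate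
9 | (R)-2,4,4-trimethyl-3-vinylcyclohex-2-en-1-ol | O[C@@H]1CCC(C)(C)C(C=C)=C1C | intermediate
10 | 4-methoxybenzyl chloride | COc1ccc(CCl)cc1 | starting material
11 | (R)-2,4,4-trimethyl-3-vinylcyclohex-2-en-1-yl 4-methoxybenzyl ether | COc1ccc(CO[C@@H]2CCC(C)(C)C(C=C)=C2C)cc1 | intermediate
12 | dimethyl acetylenedicarboxylate | COC(=O)C#CC(=O)OC | starting material
13 | dimethyl 1β-(4-methoxybenzyloxy)drima-5,8-diene-11,12-dioate (C10 methyl cis to C1–O) | COc1ccc(CO[C@@H]2CCC(C)(C)C3=CCC(C(=O)OC)=C(C(=O)OC)[C@@]23C)cc1 | intermediate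
14 | borane (as BH3·THF) | B | starting material
15 | sodium perborate (used as tetrahydrate) | [Na+].[Na+].O[B-]1(O)OO[B-](O)(O)OO1 | starting material
16 | C6 alkylborane (6α-boryl, 5α-H) of 13 | COc1ccc(CO[C@@H]2CCC(C)(C)[C@@H]3[C@@H](B)CC(C(=O)OC)=C(C(=O)OC)[C@@]23C)cc1 | intermediate
17 | dimethyl 6α-hydroxy-1β-(4-methoxybenzyloxy)-5α-drim-8-ene-11,12-dioate | COc1ccc(CO[C@@H]2CCC(C)(C)[C@@H]3[C@@H](O)CC(C(=O)OC)=C(C(=O)OC)[C@@]23C)cc1 | intermediate
18 | dilithium C6-alkoxide / C11 ester dienolate (C7=C8, C9=C11) | [Li+].[Li+].COc1ccc(CO[C@@H]2CCC(C)(C)[C@@H]3[C@@H]([O-])C=C(C(=O)OC)C(=C([O-])OC)[C@@]23C)cc1 | intermediate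
19 | dimethyl 6α-hydroxy-1β-(4-methoxybenzyloxy)-5α,9α-drim-7-ene-11,12-dioate (C9 ester β) | COc1ccc(CO[C@@H]2CCC(C)(C)[C@@H]3[C@@H](O)C=C(C(=O)OC)[C@H](C(=O)OC)[C@@]23C)cc1 | intermediate
20 | 1β-(4-methoxybenzyloxy)drim-7-ene-6α,11,12-triol | COc1ccc(CO[C@@H]2CCC(C)(C)[C@@H]3[C@@H](O)C=C(CO)[C@H](CO)[C@@]23C)cc1 | intermediate
21 | triethylsilyl trifluoromethanesulfonate | CC[Si](CC)(CC)OS(=O)(=O)C(F)(F)F | starting material
22 | 1β-(4-methoxybenzyloxy)-6α,11,12-tris(triethylsilyloxy)drim-7-ene | COc1ccc(CO[C@@H]2CCC(C)(C)[C@@H]3[C@@H](O[Si](CC)(CC)CC)C=C(CO[Si](CC)(CC)CC)[C@H](CO[Si](CC)(CC)CC)[C@@]23C)cc1 | intermediate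
23 | 6α,11,12-tris(triethylsilyloxy)drim-7-en-1β-ol | O[C@@H]1CCC(C)(C)[C@@H]2[C@@H](O[Si](CC)(CC)CC)C=C(CO[Si](CC)(CC)CC)[C@H](CO[Si](CC)(CC)CC)[C@@]12C | intermediate
24 | (E)-4-methoxycinnamoyl chloride | COc1ccc(/C=C/C(Cl)=O)cc1 | starting material
25 | 6α,11,12-tris(triethylsilyloxy)drim-7-en-1β-yl (E)-4-methoxycinnamate | COc1ccc(/C=C/C(=O)O[C@@H]2CCC(C)(C)[C@@H]3[C@@H](O[Si](CC)(CC)CC)C=C(CO[Si](CC)(CC)CC)[C@H](CO[Si](CC)(CC)CC)[C@@]23C)cc1 | intermediate
26 | 11,12-dioxo-6α-(triethylsilyloxy)drim-7-en-1β-yl (E)-4-methoxycinnamate | COc1ccc(/C=C/C(=O)O[C@@H]2CCC(C)(C)[C@@H]3[C@@H](O[Si](CC)(CC)CC)C=C(C=O)[C@H](C=O)[C@@]23C)cc1 | intermediate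
27 | 1β-O-[(E)-4-methoxycinnamoyl]-6α-hydroxypolygodial (CNP0283080.1) | COc1ccc(/C=C/C(=O)O[C@@H]2CCC(C)(C)[C@@H]3[C@@H](O)C=C(C=O)[C@H](C=O)[C@@]23C)cc1 | target

**Totals**

Total step count: 14. Longest linear sequence: 14 steps (1 → 27; the route is linear).

**Steps most likely to fail**

Step 6 (cycloaddition). The dienophile may approach C10 with too little preference for the face opposite the C1 ether, or the hindered diene may react so slowly that [1,5]‑hydrogen shift competes. Fallback: the stereocontrolling group is changed to a bulky silyl ether and exchanged after the cycloaddition. The fallback sets out from 9, which is silylated (TBDPSCl, imidazole, DMF) to the tert‑butyldiphenylsilyl ether F1. Thermal cycloaddition with 12 should then give dimethyl 1β‑(tert‑butyldiphenylsilyloxy)drima‑5,8‑diene‑11,12‑dioate F2. TBAF/AcOH frees dimethyl 1β‑hydroxydrima‑5,8‑diene‑11,12‑dioate F3; lactonisation is not expected because O1 is trans to C9. Acid‑catalysed etherification with 4‑methoxybenzyl trichloroacetimidate (cat. TfOH, CH2Cl2, 0 °C) brings the sequence back to 13.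

Step 8 (deconjugation). The lithium alkoxide next to C7 may suppress γ‑deprotonation, or the dianion may aggregate and be reprotonated at C7, returning the C8=C9 isomer. Fallback: the C6 oxygen is capped first and the isomerisation is run on a mono‑anion. The fallback sets out from 17, which is silylated (TESOTf, 2,6‑lutidine) to the 6‑O‑triethylsilyl Δ8 diester F4. LDA (1.2 equiv, THF/DMPU, −78 °C) and cold AcOH quench should give the 6‑O‑triethylsilyl Δ7 diester F5; the low temperature is kept to avoid loss of silanolate across C6–C7. DIBAL‑H reduction gives the 6‑O‑triethylsilyl 11,12‑diol F6, and silylation of the two primary hydroxyls (TESOTf, 2,6‑lutidine) comes back to the route at 22.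

Step 13 (direct oxidation of the silyl ethers). Cleavage may stall at the hindered C11 ether, or the C6 silyl group may be lost under the activating conditions, followed by over‑oxidation. Fallback: deprotection and oxidation are separated. The fallback sets out from 25; mild acid methanolysis (PPTS, MeOH/CH2Cl2, 0 °C) removes only the two primary silyl groups to give the 6‑O‑triethylsilyl 11,12‑diol cinnamate F7. A standard Swern oxidation of this free diol ((COCl)2, DMSO, −78 °C; i‑Pr2NEt) comes back to the route at 26.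

**Further compounds**

F1 | step 6 | (R)-tert-butyldiphenylsilyl ether of 9 | CC(C)(C)[Si](O[C@@H]1CCC(C)(C)C(C=C)=C1C)(c1ccccc1)c1ccccc1
F2 | step 6 | dimethyl 1β-(tert-butyldiphenylsilyloxy)drima-5,8-diene-11,12-dioate | CC(C)(C)[Si](O[C@@H]1CCC(C)(C)C2=CCC(C(=O)OC)=C(C(=O)OC)[C@@]12C)(c1ccccc1)c1ccccc1
F3 | step 6 | dimethyl 1β-hydroxydrima-5,8-diene-11,12-dioate | O[C@@H]1CCC(C)(C)C2=CCC(C(=O)OC)=C(C(=O)OC)[C@@]12C
F4 | step 8 | dimethyl 1β-(4-methoxybenzyloxy)-6α-(triethylsilyloxy)-5α-drim-8-ene-11,12-dioate | COc1ccc(CO[C@@H]2CCC(C)(C)[C@@H]3[C@@H](O[Si](CC)(CC)CC)CC(C(=O)OC)=C(C(=O)OC)[C@@]23C)cc1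
F5 | step 8 | dimethyl 1β-(4-methoxybenzyloxy)-6α-(triethylsilyloxy)-5α,9α-drim-7-ene-11,12-dioate | COc1ccc(CO[C@@H]2CCC(C)(C)[C@@H]3[C@@H](O[Si](CC)(CC)CC)C=C(C(=O)OC)[C@H](C(=O)OC)[C@@]23C)cc1
F6 | step 8 | 1β-(4-methoxybenzyloxy)-6α-(triethylsilyloxy)drim-7-ene-11,12-diol | COc1ccc(CO[C@@H]2CCC(C)(C)[C@@H]3[C@@H](O[Si](CC)(CC)CC)C=C(CO)[C@H](CO)[C@@]23C)cc1
F7 | step 13 | 11,12-dihydroxy-6α-(triethylsilyloxy)drim-7-en-1β-yl (E)-4-methoxycinnamate | COc1ccc(/C=C/C(=O)O[C@@H]2CCC(C)(C)[C@@H]3[C@@H](O[Si](CC)(CC)CC)C=C(CO)[C@H](CO)[C@@]23C)cc1
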